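**Retrosynthetic overview**

1. Numbering: ring A is C1 (butanoyl), C2 (O), C3 (CMe2), C4 (O), C5, C6 (O); C7 is the bridging CH2; ring B is C1' (on C7), C2' (O), C3' (CMe2), C4' (O), C5' (propanoyl), C6' (O). The target has no stereocentre.
2. Feature: in its C4-keto tautomer ring A is a 6,6-dimethylcyclohexa-2,4-dienone. C3 is quaternary, so the ring can never aromatise; oxygen sits on C2 and C6, and C5 carries C7, which ends at C1' of ring B. This is the pattern left when a vinylketene (C1–C4) annulates an alkoxyalkyne (C5, C6).
3. Disconnections: C1–butanoyl (last step, C-acylation of the only free ring carbon after hydrolysis of four enol ethers); C4–C5 and C1–C6 of ring A (thermal cascade of 3-ethoxy-4,4-dimethylcyclobutenone with a methoxyalkyne held on C7 of O-methylated ring B); C7–C5 (Stille coupling of a ring B bromomethyl dienone with a methoxyethynylstannane).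
4. Ring order: ring B first (dearomatising C-methylation of a phloroglucinol ketone, step 2), ring A last (step 8).

Key step: step 8

Assumption: the second O-methylation (step 3) is taken to occur on O4' of the chelated enol, giving the cross-conjugated dienone; the O6' regioisomer would be an equally usable spectator, because step 9 hydrolyses every enol ether to the same trione.

**Route**

Step 1
Reactants: 1 1-(2,4,6-trihydroxyphenyl)propan-1-one (flopropione)
Product: 2 1-(2,6-dihydroxy-4-methoxyphenyl)propan-1-one
Conditions: Me2SO4 (1.0 equiv), K2CO3 (1.1 equiv), acetone, rt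
Reagents that add atoms: dimethyl sulfate, COS(=O)(=O)OC
Why: Williamson O-methylation should select the 4-hydroxyl, the most acidic one and the only one not hydrogen-bonded to the ketone; this oxygen becomes O2' of ring B.

Step 2
Reactants: 2 1-(2,6-dihydroxy-4-methoxyphenyl)propan-1-one
Product: 3 3-hydroxy-5-methoxy-4,4,6-trimethyl-2-propanoylcyclohexa-2,5-dien-1-one (ring B as chelated enol mono-methyl ether)
Conditions: NaOMe (3.3 equiv), MeI (3.5 equiv), MeOH, 0 °C to rt
Reagents that add atoms: iodomethane, CI
Why: Alkylative dearomatisation (C-methylation of the phloroglucinol-type phenoxide, as in the classical preparation of filicinic and syncarpic acids) should methylate both free ring carbons and then one of them a second time, the two being equivalent, while the 4-methoxy group blocks a fourth C-methylation; the by-product in which one carbon is dimethylated before the other is touched cannot react further and is removed by chromatography.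

Step 3
Reactants: 3 3-hydroxy-5-methoxy-4,4,6-trimethyl-2-propanoylcyclohexa-2,5-dien-1-one
Product: 4 3,5-dimethoxy-2,4,4-trimethyl-6-propanoylcyclohexa-2,5-dien-1-one (ring B bis-methyl enol ether with C7 as a methyl group)
Conditions: TMSCHN2 (2 equiv), toluene/MeOH 4:1, 0 °C to rt
Reagents that add atoms: trimethylsilyldiazomethane, C[Si](C)(C)C=[N+]=[N-]
Why: O-methylation of the acidic chelated enol by the diazoalkane in the presence of methanol is a neutral method that avoids C-methylation at C5' and should leave ring B without any acidic proton.

Step 4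
Reactants: 4 3,5-dimethoxy-2,4,4-trimethyl-6-propanoylcyclohexa-2,5-dien-1-one
Product: 5 2-(bromomethyl)-3,5-dimethoxy-4,4-dimethyl-6-propanoylcyclohexa-2,5-dien-1-one
Conditions: NBS (1.05 equiv), AIBN (5 mol %), solid NaHCO3, PhCF3, 80 °C
Reagents that add atoms: N-bromosuccinimide, O=C1CCC(=O)N1Br
Why: Wohl–Ziegler bromination should take the C7 methyl group, the only allylic C–H position (C3' is quaternary), through a radical delocalised into the C1'=C2' enol ether, as in known side-chain brominations of 2-methyl-3-alkoxyenones; the solid base keeps HBr from cleaving the enol ethers.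

Step 5
Reactants: 6 2-chloro-1,1-dimethoxyethane (chloroacetaldehyde dimethyl acetal)
Product: 8 tributyl(methoxyethynyl)stannane, via lithium methoxyacetylide 7 (not isolated)
Conditions: LiNEt2 (3.1 equiv, from Et2NH and n-BuLi), THF, 0 °C to rt; then Bu3SnCl, −78 °C to rt
Reagents that add atoms: tributyltin chloride, CCCC[Sn](Cl)(CCCC)CCCC
Why: Two base-induced eliminations (methanol, then HCl) and deprotonation, the known one-flask entry to alkoxyacetylides, give the lithium acetylide, which is stannylated at carbon by salt metathesis; a methoxy and not an ethoxy alkyne is made because it cannot lose an alkene by retro-ene reaction in the hot key step.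

Step 6
Reactants: 5 2-(bromomethyl)-3,5-dimethoxy-4,4-dimethyl-6-propanoylcyclohexa-2,5-dien-1-one; 8 tributyl(methoxyethynyl)stannane
Product: 9 3,5-dimethoxy-2-(3-methoxyprop-2-yn-1-yl)-4,4-dimethyl-6-propanoylcyclohexa-2,5-dien-1-one (ring B bis-methyl enol ether carrying the methoxyalkyne on C7)
Conditions: Pd2(dba)3 (2.5 mol %), P(2-furyl)3 (10 mol %), THF, 40 °C; chromatography on Et3N-deactivated silica
Reagents that add atoms: none
Why: Stille coupling of an allylic bromide with an alkynylstannane (oxidative addition of the C7–Br bond to zerovalent palladium, alkynyl transfer from tin, reductive elimination at the primary C7 terminus) should give the skipped enyne under neutral conditions that spare the ynol ether and both ring B ketones.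

Step 7
Reactants: 10 2-methylpropanoyl chloride (isobutyryl chloride); 11 ethoxyethyne (ethoxyacetylene)
Product: 13 3-ethoxy-4,4-dimethylcyclobut-2-en-1-one, via dimethylketene 12 (not isolated)
Conditions: Et3N (1.2 equiv), Et2O, rt, 24 h
Reagents that add atoms: none
Why: Dehydrochlorination gives dimethylketene, which adds to the alkoxyalkyne in a thermal [2+2] cycloaddition; the nucleophilic CH carbon of ethoxyethyne bonds to the ketene carbonyl carbon, which fixes the 3-ethoxy-4,4-dimethyl pattern.

Step 8
Reactants: 9 3,5-dimethoxy-2-(3-methoxyprop-2-yn-1-yl)-4,4-dimethyl-6-propanoylcyclohexa-2,5-dien-1-one; 13 3-ethoxy-4,4-dimethylcyclobut-2-en-1-one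
Product: 17 2-[(4-ethoxy-2-methoxy-5,5-dimethyl-6-oxocyclohexa-1,3-dien-1-yl)methyl]-3,5-dimethoxy-4,4-dimethyl-6-propanoylcyclohexa-2,5-dien-1-one (ring A dienone bis-enol ether joined through C7 to protected ring B), via vinylketene 14 (not isolated), via 4-alkenylcyclobutenone 15 (not isolated), via dienylketene 16 (not isolated)
Conditions: 13 (2.5 equiv), toluene (0.5 M in 9), 110 °C, sealed tube, argon
Reagents that add atoms: none
Why: Proposed new method: at 110 °C 13 should open by conrotatory 4π ring opening to vinylketene 14, whose ketene C=C adds across the ynol ether of 9 in a [2+2] cycloaddition (ketene carbonyl carbon, the future C4, to the nucleophilic alkyne carbon that carries C7, the future C5; ketene α-carbon, the future C1, to the methoxy-bearing carbon, the future C6) to give 15, which opens again to dienylketene 16 and closes to ring A. The closest known reaction types are the thermal benzannulation of cyclobutenones with alkoxyalkynes through vinylketenes and the thermal recyclisation of dienylketenes to 6,6-disubstituted cyclohexa-2,4-dienones; new here are the 3-alkoxy-4,4-dimethylcyclobutenone partner, whose quaternary C3 rules out the final enolisation to a phenol so that the cascade must stop at the dienone, and the ring B substituent on the propargylic carbon. Ring A is closed by a thermal disrotatory 6π electrocyclisation in which the ketene carbon bonds to the dimethyl-substituted diene terminus (C3–C4 bond); no stereocentre is created, and the single stereocentre of 15 is erased when it opens. The step needs the [2+2] regiochemistry, which the oxygen-polarised alkyne secures, and inward rotation of the alkenyl group when 15 opens, which need not be favoured kinetically because the opening is reversible and only the inward isomer is drained by the 6π closure. The ring B enol ethers are tetrasubstituted and deactivated by conjugation, the methoxyalkyne has no retro-ene pathway, and no acid, base or free enol is present that could cleave or scramble the C7 bridge.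

Step 9
Reactants: 17 ring A dienone bis-enol ether joined through C7 to protected ring B
Product: 18 2-[(2,4-dihydroxy-3,3-dimethyl-6-oxocyclohexa-1,4-dien-1-yl)methyl]-3,5-dihydroxy-4,4-dimethyl-6-propanoylcyclohexa-2,5-dien-1-one (target without the butanoyl group)
Conditions: 2 M HCl, THF, 50 °C
Reagents that add atoms: water, O
Why: Acid hydrolysis of enol ethers and vinylogous esters (C-protonation, addition of water, loss of alcohol) should free all four oxygens, ring A reacting fastest through protonation at C1 between its two alkoxy-bearing carbons, while the C7 bridge, which is known to break through enolate (retro-Michael) pathways in base, should hold in dilute acid.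

Step 10
Reactants: 18 target without the butanoyl group; 19 butanoic acid
Product: 21 target CNP0260944.0, via ring A enol butanoate 20 (not isolated)
Conditions: DCC (1.2 equiv), DMAP (1.2 equiv), CH2Cl2, 0 °C to rt
Reagents that add atoms: none
Why: Carbodiimide esterification of a ring A enol followed by DMAP-mediated O-to-C acyl migration (the acylation used for 2-acylcyclohexane-1,3-diones and 3-acyltetronic acids) should place the butanoyl group on C1, the only ring carbon that still carries hydrogen, where it is held as the chelated triketone; acyl groups that land on ring B oxygens cannot migrate to carbon and are lost on work-up.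

**Compound list**

1 | 1-(2,4,6-trihydroxyphenyl)propan-1-one (flopropione) | CCC(=O)c1c(O)cc(O)cc1O | starting material
2 | 1-(2,6-dihydroxy-4-methoxyphenyl)propan-1-one | CCC(=O)c1c(O)cc(OC)cc1O | intermediate
3 | 3-hydroxy-5-methoxy-4,4,6-trimethyl-2-propanoylcyclohexa-2,5-dien-1-one | CCC(=O)C1=C(O)C(C)(C)C(OC)=C(C)C1=O | intermediate
4 | 3,5-dimethoxy-2,4,4-trimethyl-6-propanoylcyclohexa-2,5-dien-1-one | CCC(=O)C1=C(OC)C(C)(C)C(OC)=C(C)C1=O | intermediate
5 | 2-(bromomethyl)-3,5-dimethoxy-4,4-dimethyl-6-propanoylcyclohexa-2,5-dien-1-one | CCC(=O)C1=C(OC)C(C)(C)C(OC)=C(CBr)C1=O | intermediate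
6 | 2-chloro-1,1-dimethoxyethane | COC(CCl)OC | starting material
7 | lithium methoxyacetylide | [Li]C#COC | intermediate
8 | tributyl(methoxyethynyl)stannane | CCCC[Sn](CCCC)(CCCC)C#COC | intermediate
9 | 3,5-dimethoxy-2-(3-methoxyprop-2-yn-1-yl)-4,4-dimethyl-6-propanoylcyclohexa-2,5-dien-1-one | CCC(=O)C1=C(OC)C(C)(C)C(OC)=C(CC#COC)C1=O | intermediate
10 | 2-methylpropanoyl chloride | CC(C)C(Cl)=O | starting material
11 | ethoxyethyne | CCOC#C | starting material
12 | dimethylketene | CC(C)=C=O | intermediate
13 | 3-ethoxy-4,4-dimethylcyclobut-2-en-1-one | CCOC1=CC(=O)C1(C)C | intermediate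
14 | 3-ethoxy-4-methylpenta-1,3-dien-1-one (vinylketene) | CCOC(C=C=O)=C(C)C | intermediate
15 | 4-(1-ethoxy-2-methylprop-1-en-1-yl)-3-methoxy-2-[(protected ring B)methyl]cyclobut-2-en-1-one, racemic | CCOC(=C(C)C)C1C(=O)C(CC2=C(OC)C(C)(C)C(OC)=C(C(=O)CC)C2=O)=C1OC | intermediate
16 | dienylketene, 5-ethoxy-3-methoxy-6-methyl-2-[(protected ring B)methyl]hepta-1,3,5-trien-1-one, alkenyl group cis to the ketene carbon | CCOC(=C(C)C)/C=C(OC)\C(=C=O)CC1=C(OC)C(C)(C)C(OC)=C(C(=O)CC)C1=O | intermediate
17 | 2-[(4-ethoxy-2-methoxy-5,5-dimethyl-6-oxocyclohexa-1,3-dien-1-yl)methyl]-3,5-dimethoxy-4,4-dimethyl-6-propanoylcyclohexa-2,5-dien-1-one | CCOC1=CC(OC)=C(CC2=C(OC)C(C)(C)C(OC)=C(C(=O)CC)C2=O)C(=O)C1(C)C | intermediate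
18 | 2-[(2,4-dihydroxy-3,3-dimethyl-6-oxocyclohexa-1,4-dien-1-yl)methyl]-3,5-dihydroxy-4,4-dimethyl-6-propanoylcyclohexa-2,5-dien-1-one | CCC(=O)C1=C(O)C(C)(C)C(O)=C(CC2=C(O)C(C)(C)C(O)=CC2=O)C1=O | intermediate
19 | butanoic acid | CCCC(O)=O | starting material
20 | ring A enol butanoate of 18 (ester on O2) | CCCC(=O)OC1=CC(=O)C(CC2=C(O)C(C)(C)C(O)=C(C(=O)CC)C2=O)=C(O)C1(C)C | intermediate
21 | CNP0260944.0, 2-butanoyl-6-[(2,4-dihydroxy-3,3-dimethyl-6-oxo-5-propanoylcyclohexa-1,4-dien-1-yl)methyl]-3,5-dihydroxy-4,4-dimethylcyclohexa-2,5-dien-1-one | CCCC(=O)C1=C(O)C(C)(C)C(O)=C(CC2=C(O)C(C)(C)C(O)=C(C(=O)CC)C2=O)C1=O | target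

**Step count and risks**

Total: 10 steps. Longest linear sequence: 8 steps (steps 1, 2, 3, 4, 6, 8, 9, 10).

Steps most likely to fail:

1. Step 8 (Proposed new method). The vinylketene may be drained by a 1,5-hydrogen shift from one of its terminal methyl groups to the ketene carbon, or by self-addition, before the hindered ynol ether traps it; the second ring opening may also stall at the cyclobutenone stage. Fallback by known chemistry, setting out from 5 and returning at 21: butanoylfilicinic acid F1 is made from commercial 1-(2,4,6-trihydroxyphenyl)butan-1-one by dearomatising C-dimethylation (NaOMe, MeI, MeOH). Its anion (NaOMe 1 equiv, MeOH, 0 °C) is C-alkylated at its only free ring carbon by bromide 5, as in the C-prenylation of acylfilicinic acids, to give the half-protected dimer F2. Hydrolysis with 2 M HCl in THF then removes the two methyl groups of ring B and gives 21 directly.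

2. Step 6. Ionisation of the bromide with loss of the neighbouring O-methyl group, or hydration and protodestannylation of the alkoxyalkyne at the metal, may outrun the cross-coupling. Fallback, setting out from 5 and the acetylide 7 of step 5 and returning at 9: the tin reagent and the palladium cycle are given up. Acetylide 7 is converted with CuBr·SMe2 into (methoxyethynyl)copper F3, which displaces the bromide of 5 in a direct SN2 substitution (THF, −78 to −20 °C). The soft copper acetylide should attack the allylic carbon faster than the ring B ketones.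

3. Step 4. Hydrogen abstraction at the propanoyl α-methylene, double bromination and HBr-induced loss of O-methyl groups may compete with bromination of the C7 methyl group. Fallback, setting out from 2 and returning at 5: C7 is brought in at the aldehyde oxidation level, so no C–H bromination is needed. Vilsmeier–Haack formylation of 2 (POCl3, DMF) gives the formyl ketone F4. Dearomatising gem-dimethylation of the one remaining free ring carbon (NaOMe, MeI, MeOH) gives the formyl enol mono-ether F5, and O-methylation with TMSCHN2 gives the aldehyde bis-enol ether F6. Reduction of the aldehyde alone (NaBH4, CeCl3·7H2O, MeOH, −40 °C) gives the allylic alcohol F7, and an Appel reaction (CBr4, PPh3, CH2Cl2, 0 °C) converts it into 5 under neutral conditions.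

**Further compounds**

F1 | step 8 | 2-butanoyl-3,5-dihydroxy-4,4-dimethylcyclohexa-2,5-dien-1-one (butanoylfilicinic acid) | CCCC(=O)C1=C(O)C(C)(C)C(O)=CC1=O
F2 | step 8 | 2-butanoyl-3,5-dihydroxy-6-[(2,4-dimethoxy-3,3-dimethyl-6-oxo-5-propanoylcyclohexa-1,4-dien-1-yl)methyl]-4,4-dimethylcyclohexa-2,5-dien-1-one | CCCC(=O)C1=C(O)C(C)(C)C(O)=C(CC2=C(OC)C(C)(C)C(OC)=C(C(=O)CC)C2=O)C1=O
F3 | step 6 | (methoxyethynyl)copper | [Cu]C#COC
F4 | step 4 | 2,4-dihydroxy-6-methoxy-3-propanoylbenzaldehyde | CCC(=O)c1c(O)cc(OC)c(C=O)c1O
F5 | step 4 | 4-hydroxy-2-methoxy-3,3-dimethyl-6-oxo-5-propanoylcyclohexa-1,4-diene-1-carbaldehyde | CCC(=O)C1=C(O)C(C)(C)C(OC)=C(C=O)C1=O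
F6 | step 4 | 2,4-dimethoxy-3,3-dimethyl-6-oxo-5-propanoylcyclohexa-1,4-diene-1-carbaldehyde | CCC(=O)C1=C(OC)C(C)(C)C(OC)=C(C=O)C1=O
F7 | step 4 | 2-(hydroxymethyl)-3,5-dimethoxy-4,4-dimethyl-6-propanoylcyclohexa-2,5-dien-1-one | CCC(=O)C1=C(OC)C(C)(C)C(OC)=C(CO)C1=O
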